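**Retrosynthetic overview**
Ring numbering used throughout: C1 carries the aroyl group, C2 the prenyl group, C3 the methyl group, C3=C4 is the double bond, C5 is CH2, C6 carries phenyl.
1. Target 23 ⇐ bis-MOM ketone 22 ⇐ aldehyde 16 + aryllithium 20; aldehyde 16 ⇐ cyclohexa-1,4-diene-1-carbaldehyde 14 by conjugate phenylation at C6 and kinetic protonation at C1.
2. 14 ⇐ Diels–Alder adduct 9 (C3 acyl group reduced to CH3, C1–CH2OSi unmasked to CHO).
3. 9 ⇐ diene 5 (C2=C1–C6=C5, an ocimene-type triene with CH2OSi on C1) + N-propioloylpyrazole 8 (C3≡C4); the cycloaddition makes the C2–C3 and C4–C5 bonds together.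
4. Enabling feature: in the cyclohexene ring the prenyl-bearing C2 lies between two ring carbons, C1 and C3, that each carry one exocyclic carbon (the ketone carbon on C1, the methyl carbon on C3), while C4 and C5 carry only hydrogen. C3≡C4 can therefore come from a propiolic acid unit whose carbonyl carbon becomes the C3 methyl group, and C1 can be an inner diene carbon that carries the future ketone carbon.
5. Ring order: the cyclohexene ring is the only ring formed (step 4); the phenyl ring (step 9) and the trioxygenated benzene ring (step 12) are bought and attached afterwards.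

Key step: step 4

Assumption: the L-configured ligand in step 4 is taken to give the (6S) adduct 9; if the opposite sense is found, the D-configured ligand is used and nothing else changes.

**Step 1**
Reactants: 1 prop-2-yn-1-ol; 2 1-bromo-3-methylbut-2-ene (prenyl bromide)
Product: 4 (2Z)-2-ethenyl-6-methylhepta-2,5-dien-1-ol, via alkenylmagnesium chelate 3 (not isolated)
Conditions: CH2=CHMgCl (3 equiv), CuI (10 mol %), THF, 0 °C → 25 °C; then 2 (2.5 equiv), −20 °C → 25 °C; aq. NH4Cl
Reagents that add atoms: vinylmagnesium chloride, C=C[Mg]Cl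
Why: Alkoxide-directed, copper-catalysed anti-carbomagnesiation of the propargylic alcohol puts vinyl on the inner carbon and magnesium on the terminal carbon in a five-membered chelate, and copper-catalysed allylic alkylation with retention at the alkenyl carbon then places the prenyl group cis to CH2O and trans to vinyl, the geometry in which the diene can reach its s-cis form.

**Step 2**
Reactants: 4 (2Z)-2-ethenyl-6-methylhepta-2,5-dien-1-ol
Product: 5 tert-butyl{[(2Z)-2-ethenyl-6-methylhepta-2,5-dien-1-yl]oxy}dimethylsilane
Conditions: TBSCl, imidazole, CH2Cl2, 0 °C → 25 °C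
Reagents that add atoms: tert-butyldimethylsilyl chloride, CC(C)(C)[Si](C)(C)Cl
Why: Silyl ether formation at the primary allylic alcohol masks the hydroxyl against the Lewis acid of step 4 and the hydride reagents of steps 5 and 6.

**Step 3**
Reactants: 6 propiolic acid; 7 3,5-dimethyl-1H-pyrazole
Product: 8 1-(3,5-dimethyl-1H-pyrazol-1-yl)prop-2-yn-1-one
Conditions: DCC, CH2Cl2, 0 °C
Reagents that add atoms: none
Why: Carbodiimide-mediated N-acylation of the symmetrical pyrazole gives the alkynoyl dienophile with a two-point binding site (carbonyl O and pyrazole N2) for the copper catalyst.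

**Step 4**
Reactants: 5 tert-butyl{[(2Z)-2-ethenyl-6-methylhepta-2,5-dien-1-yl]oxy}dimethylsilane; 8 1-(3,5-dimethyl-1H-pyrazol-1-yl)prop-2-yn-1-one
Product: 9 [(6S)-5-({[tert-butyl(dimethyl)silyl]oxy}methyl)-6-(3-methylbut-2-en-1-yl)cyclohexa-1,4-dien-1-yl](3,5-dimethyl-1H-pyrazol-1-yl)methanone
Conditions: 5 (1.5 equiv), Cu(NTf2)2 (10 mol %), 3-(2-naphthyl)-L-alanine-derived amide ligand (11 mol %), 4 Å molecular sieves, MeCN, −40 °C → 0 °C
Reagents that add atoms: none
Why: The divalent copper centre binds the carbonyl oxygen and N2 of the pyrazole amide and lowers the alkyne LUMO, and the s-cis diene adds in a concerted but asynchronous Diels–Alder reaction in which the unsubstituted terminus C5 bonds first to the alkyne β-carbon C4 and the prenyl-bearing terminus C2 then bonds to the acyl-bearing carbon C3. The closest known reaction type is the enantioselective Diels–Alder reaction of N-propioloylpyrazoles with dienes under Cu(NTf2)2–amino acid amide catalysis, and the orientation is the one that ocimene-type dienes show with acyl-activated dienophiles. The six-membered carbocycle is closed by an intermolecular [4+2] cycloaddition, suprafacial on both partners, which gives the cyclohexa-1,4-diene with the C3=C4 double bond of the target already in place. The only new stereocentre, C2, is controlled by the catalyst: the naphthyl group of the ligand covers one face of the chelated dienophile, so the diene meets the open face with one of its two enantiotopic faces. The step needs regioselectivity (acyl carbon next to the prenyl-bearing carbon), secured by the alkyl substituent on the diene terminus C2 and the unhindered CH2 terminus C5 while the CH2OSi group on C1 is only a weak director, and chemoselectivity for the diene over the isolated trisubstituted alkene of the prenyl group, which cannot act as a diene.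

**Step 5**
Reactants: 9 (Diels–Alder adduct)
Product: 10 [(6R)-5-({[tert-butyl(dimethyl)silyl]oxy}methyl)-6-(3-methylbut-2-en-1-yl)cyclohexa-1,4-dien-1-yl]methanol
Conditions: i-Bu2AlH (2.5 equiv), CH2Cl2, −78 °C → −40 °C
Reagents that add atoms: none
Why: Hydride reduction of the activated N-acylpyrazole (1,2-reduction through the aldehyde) releases the pyrazole and gives the primary allylic alcohol without touching the silyl ether or the stereocentre; the descriptor changes from S to R only because the priorities change.

**Step 6**
Reactants: 10 (allylic alcohol)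
Product: 12 tert-butyl(dimethyl){[(6R)-5-methyl-6-(3-methylbut-2-en-1-yl)cyclohexa-1,4-dien-1-yl]methoxy}silane, via allylic sulfate monoester 11 (not isolated)
Conditions: SO3·pyridine, THF, 0 °C; then LiAlH4, THF, 0 °C → 25 °C
Reagents that add atoms: none
Why: Reductive deoxygenation by sulfation and direct SN2 hydride displacement of the primary allylic sulfate turns CH2OH into the C3 methyl group without allylic transposition.

**Step 7**
Reactants: 12 (silyl ether)
Product: 13 [(6R)-5-methyl-6-(3-methylbut-2-en-1-yl)cyclohexa-1,4-dien-1-yl]methanol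
Conditions: Bu4NF, THF, 0 °C
Reagents that add atoms: none
Why: Fluoride-mediated desilylation frees the primary allylic alcohol on C1 under conditions that do not affect the skipped diene.

**Step 8**
Reactants: 13 (dienyl methanol)
Product: 14 (6R)-5-methyl-6-(3-methylbut-2-en-1-yl)cyclohexa-1,4-diene-1-carbaldehyde
Conditions: DMP (1,1,1-triacetoxy-1,1-dihydro-1,2-benziodoxol-3(1H)-one), NaHCO3, CH2Cl2, 0 °C, under argon; used at once
Reagents that add atoms: none
Why: Buffered periodinane oxidation of the allylic alcohol gives the enal without a base or a dehydrogenating oxidant that could aromatise the 1,4-diene.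

**Step 9**
Reactants: 14 (dienal)
Product: 16 (1R,2S,6R)-3-methyl-2-(3-methylbut-2-en-1-yl)-6-phenylcyclohex-3-ene-1-carbaldehyde, via trimethylsilyl enol ether 15 (not isolated)
Conditions: PhMgBr (1.5 equiv), CuBr·SMe2 (10 mol %), Me3SiCl, THF, −78 °C; then 0.5 M HCl, THF, 0 °C, short contact
Reagents that add atoms: phenylmagnesium bromide, Br[Mg]c1ccccc1
Why: Copper-catalysed, chlorosilane-accelerated conjugate addition should deliver phenyl to C6 anti to the pseudoaxial prenyl group on C2, and kinetic axial protonation of the enol ether at C1, again anti to that prenyl group (phenyl equatorial, enol oxygen on the C2 side so no allylic strain at C6), should set the 1,2-cis-1,6-trans arrangement.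

**Step 10**
Reactants: 17 5-methoxybenzene-1,3-diol
Product: 18 1-methoxy-3,5-bis(methoxymethoxy)benzene
Conditions: MOMCl, i-Pr2NEt, CH2Cl2, 0 °C → 25 °C
Reagents that add atoms: chloromethyl methyl ether, COCCl
Why: O-alkylation of both phenols as methoxymethyl acetals gives ethers that tolerate the aryllithium and are removed by mild acid at the end.

**Step 11**
Reactants: 18 1-methoxy-3,5-bis(methoxymethoxy)benzene
Product: 19 2-bromo-1-methoxy-3,5-bis(methoxymethoxy)benzene
Conditions: NBS, MeCN, −20 °C → 0 °C
Reagents that add atoms: N-bromosuccinimide, O=C1CCC(=O)N1Br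
Why: Electrophilic aromatic bromination should favour the two equivalent positions between OMe and OMOM over the more hindered position between the two OMOM groups; the minor isomer is removed by chromatography.

**Step 12**
Reactants: 19 2-bromo-1-methoxy-3,5-bis(methoxymethoxy)benzene; 16 (aldehyde)
Product: 21 [2-methoxy-4,6-bis(methoxymethoxy)phenyl][(1R,2S,6R)-3-methyl-2-(3-methylbut-2-en-1-yl)-6-phenylcyclohex-3-en-1-yl]methanol, via aryllithium 20 (not isolated)
Conditions: n-BuLi, THF, −78 °C; then 16, −78 °C; aq. NH4Cl
Reagents that add atoms: none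
Why: Bromine–lithium exchange and 1,2-addition of the aryllithium to the aldehyde at low temperature form the C(aryl)–C bond faster than the α-branched aldehyde enolises; the new carbinol centre is not controlled and is removed in step 13.

**Step 13**
Reactants: 21 (carbinol, both epimers)
Product: 22 [2-methoxy-4,6-bis(methoxymethoxy)phenyl][(1R,2S,6R)-3-methyl-2-(3-methylbut-2-en-1-yl)-6-phenylcyclohex-3-en-1-yl]methanone
Conditions: DMP, NaHCO3, CH2Cl2, 0 °C → 25 °C
Reagents that add atoms: none
Why: Neutral periodinane oxidation of the benzylic carbinol gives the aryl ketone without enolising C1.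

**Step 14**
Reactants: 22 (bis-MOM ketone)
Product: 23 (2,4-dihydroxy-6-methoxyphenyl)[(1R,2S,6R)-3-methyl-2-(3-methylbut-2-en-1-yl)-6-phenylcyclohex-3-en-1-yl]methanone (isopanduratin A)
Conditions: HCl (3 M), MeOH, 25–40 °C
Reagents that add atoms: none
Why: Acid-catalysed acetal cleavage removes both MOM groups under conditions mild enough for the trisubstituted alkenes and for the hindered ketone, which enolises slowly.

**Compound list**
1 | prop-2-yn-1-ol | C#CCO | starting material
2 | 1-bromo-3-methylbut-2-ene (prenyl bromide) | CC(C)=CCBr | starting material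
3 | alkenylmagnesium chelate (4-ethenyl-2,5-dihydro-1,2-oxamagnesole) | C=CC1=C[Mg]OC1 | intermediate
4 | (2Z)-2-ethenyl-6-methylhepta-2,5-dien-1-ol | OC/C(C=C)=C\CC=C(C)C | intermediate
5 | tert-butyl{[(2Z)-2-ethenyl-6-methylhepta-2,5-dien-1-yl]oxy}dimethylsilane | CC(C)(C)[Si](C)(C)OC/C(C=C)=C\CC=C(C)C | intermediate
6 | propiolic acid | C#CC(=O)O | starting material
7 | 3,5-dimethyl-1H-pyrazole | Cc1cc(C)n[nH]1 | starting material
8 | 1-(3,5-dimethyl-1H-pyrazol-1-yl)prop-2-yn-1-one | C#CC(=O)n1nc(C)cc1C | intermediate
9 | [(6S)-5-({[tert-butyl(dimethyl)silyl]oxy}methyl)-6-(3-methylbut-2-en-1-yl)cyclohexa-1,4-dien-1-yl](3,5-dimethyl-1H-pyrazol-1-yl)methanone | CC(C)(C)[Si](C)(C)OCC1=CCC=C(C(=O)n2nc(C)cc2C)[C@H]1CC=C(C)C | intermediate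
10 | [(6R)-5-({[tert-butyl(dimethyl)silyl]oxy}methyl)-6-(3-methylbut-2-en-1-yl)cyclohexa-1,4-dien-1-yl]methanol | CC(C)(C)[Si](C)(C)OCC1=CCC=C(CO)[C@H]1CC=C(C)C | intermediate
11 | pyridinium sulfate monoester of 10 | CC(C)(C)[Si](C)(C)OCC1=CCC=C(COS(=O)(=O)[O-])[C@H]1CC=C(C)C.c1cc[nH+]cc1 | intermediate
12 | tert-butyl(dimethyl){[(6R)-5-methyl-6-(3-methylbut-2-en-1-yl)cyclohexa-1,4-dien-1-yl]methoxy}silane | CC(C)(C)[Si](C)(C)OCC1=CCC=C(C)[C@H]1CC=C(C)C | intermediate
13 | [(6R)-5-methyl-6-(3-methylbut-2-en-1-yl)cyclohexa-1,4-dien-1-yl]methanol | OCC1=CCC=C(C)[C@H]1CC=C(C)C | intermediate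
14 | (6R)-5-methyl-6-(3-methylbut-2-en-1-yl)cyclohexa-1,4-diene-1-carbaldehyde | O=CC1=CCC=C(C)[C@H]1CC=C(C)C | intermediate
15 | trimethylsilyl enol ether of 16 (silyloxy group on the C2 side) | C[Si](C)(C)O/C=C1\[C@H](CC=C(C)C)C(C)=CC[C@H]1c1ccccc1 | intermediate
16 | (1R,2S,6R)-3-methyl-2-(3-methylbut-2-en-1-yl)-6-phenylcyclohex-3-ene-1-carbaldehyde | O=C[C@@H]1[C@H](CC=C(C)C)C(C)=CC[C@H]1c1ccccc1 | intermediate
17 | 5-methoxybenzene-1,3-diol | COc1cc(O)cc(O)c1 | starting material
18 | 1-methoxy-3,5-bis(methoxymethoxy)benzene | COCOc1cc(OC)cc(OCOC)c1 | intermediate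
19 | 2-bromo-1-methoxy-3,5-bis(methoxymethoxy)benzene | COc1cc(OCOC)cc(OCOC)c1Br | intermediate
20 | [2-methoxy-4,6-bis(methoxymethoxy)phenyl]lithium | [Li]c1c(OC)cc(OCOC)cc1OCOC | intermediate
21 | [2-methoxy-4,6-bis(methoxymethoxy)phenyl][(1R,2S,6R)-3-methyl-2-(3-methylbut-2-en-1-yl)-6-phenylcyclohex-3-en-1-yl]methanol (both carbinol epimers) | COc1cc(OCOC)cc(OCOC)c1C(O)[C@@H]1[C@H](CC=C(C)C)C(C)=CC[C@H]1c1ccccc1 | intermediate
22 | [2-methoxy-4,6-bis(methoxymethoxy)phenyl][(1R,2S,6R)-3-methyl-2-(3-methylbut-2-en-1-yl)-6-phenylcyclohex-3-en-1-yl]methanone | COc1cc(OCOC)cc(OCOC)c1C(=O)[C@@H]1[C@H](CC=C(C)C)C(C)=CC[C@H]1c1ccccc1 | intermediate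
23 | (2,4-dihydroxy-6-methoxyphenyl)[(1R,2S,6R)-3-methyl-2-(3-methylbut-2-en-1-yl)-6-phenylcyclohex-3-en-1-yl]methanone (isopanduratin A) | COc1cc(O)cc(O)c1C(=O)[C@@H]1[C@H](CC=C(C)C)C(C)=CC[C@H]1c1ccccc1 | target

**Step count and risks**
Total step count: 14. Longest linear sequence: 11 steps (1, 2, 4, 5, 6, 7, 8, 9, 12, 13, 14).

Steps most likely to fail:

Step 4. The diene may sit over the copper-bound alkynoyl unit in both orientations (low enantiomeric excess), the regiochemistry may erode because the substituents on C1 and C2 direct in opposite senses, or the Lewis acid may degrade the diene. The fallback changes the mode of activation from a chelating Lewis acid on an acylpyrazole to covalent iminium activation of an ynal, a known reaction type for propynal. It sets out from 5: prop-2-ynal (made by oxidation of 1) and (2S,5S)-5-benzyl-2-tert-butyl-3-methylimidazolidin-4-one trifluoroacetate (20 mol %, or its enantiomer, whichever gives the 6S product) in MeCN at −40 °C should give (6S)-5-({[tert-butyl(dimethyl)silyl]oxy}methyl)-6-(3-methylbut-2-en-1-yl)cyclohexa-1,4-diene-1-carbaldehyde F1. Luche reduction (NaBH4, CeCl3, MeOH, −40 °C) then gives 10, where the route is rejoined.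

Step 9. The C1 configuration may be lost, either by protonation of the enol ether from the wrong face or by enolisation of the α-branched aldehyde on handling; both epimers of an aldehyde are expected to be close in energy, so equilibration would not repair it. The fallback sets C1 on a metalated nitrile, which is linear, has no allylic strain towards C6 and gives a configurationally robust product. It sets out from 16 obtained as a mixture at C1: NH2OH·HCl and pyridine, then Ac2O at 80 °C, should give 3-methyl-2-(3-methylbut-2-en-1-yl)-6-phenylcyclohex-3-ene-1-carbonitrile F2 as a C1 mixture with (2S,6R) fixed. Deprotonation with LiN(i-Pr)2 in THF at −78 °C and kinetic axial protonation with 2,6-di-tert-butylphenol, anti to the pseudoaxial prenyl group, should give (1R,2S,6R)-3-methyl-2-(3-methylbut-2-en-1-yl)-6-phenylcyclohex-3-ene-1-carbonitrile F3. Reduction with i-Bu2AlH (toluene, −78 °C) and mild hydrolysis returns 16, used at once in step 12.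

Step 1. The alkenylmagnesium chelate may be alkylated at the tertiary end of the prenyl unit (allylic transposition) or be protonated before it is alkylated. The fallback builds the same trisubstituted alkene by syn-hydrostannation and cross-coupling. It sets out from 1 and 2: CuI, K2CO3 and NaI in DMF should give 6-methylhept-5-en-2-yn-1-ol F4. Syn-hydrostannation (Bu3SnH, PdCl2(PPh3)2, THF, 0 °C) with tin on the carbon next to the carbinol should give (2E)-6-methyl-2-(tributylstannyl)hepta-2,5-dien-1-ol F5. Stille coupling with vinyl bromide (Pd(PPh3)4, CuI, DMF, 50 °C) with retention of geometry then gives 4, where the route is rejoined.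

**Further compounds**
F1 | step 4 | (6S)-5-({[tert-butyl(dimethyl)silyl]oxy}methyl)-6-(3-methylbut-2-en-1-yl)cyclohexa-1,4-diene-1-carbaldehyde | CC(C)(C)[Si](C)(C)OCC1=CCC=C(C=O)[C@H]1CC=C(C)C
F2 | step 9 | (2S,6R)-3-methyl-2-(3-methylbut-2-en-1-yl)-6-phenylcyclohex-3-ene-1-carbonitrile (mixture at C1) | N#CC1[C@H](CC=C(C)C)C(C)=CC[C@H]1c1ccccc1
F3 | step 9 | (1R,2S,6R)-3-methyl-2-(3-methylbut-2-en-1-yl)-6-phenylcyclohex-3-ene-1-carbonitrile | N#C[C@@H]1[C@H](CC=C(C)C)C(C)=CC[C@H]1c1ccccc1
F4 | step 1 | 6-methylhept-5-en-2-yn-1-ol | OCC#CCC=C(C)C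
F5 | step 1 | (2E)-6-methyl-2-(tributylstannyl)hepta-2,5-dien-1-ol | OC/C([Sn](CCCC)(CCCC)CCCC)=C\CC=C(C)C
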